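## Structural features

The target is a sesquineolignan built from three guaiacyl (4-oxy-3-methoxyphenyl) rings: a 2,5-diaryl-3,4-dimethyloxolane (O1, C2 with ring A, C3, C4, C5 with ring B) whose ring B phenol oxygen is etherified by C8' of a 1-arylpropan-1-ol chain (C7' is the carbinol carrying ring C, C8' carries the methyl group). The oxolane holds four contiguous stereocentres, C2 (S), C3 (R), C4 (S) and C5 (S): ring A and both methyl groups are cis on one face, and ring B at C5 is trans to the C4 methyl. The side chain adds a second, isolated pair of neighbouring stereocentres, C8' (R) and C7' (S), in the erythro relationship. Fragile elements are the two free phenols para to benzylic C–O bonds (quinone methide formation, acid-induced epimerisation at C2, C5 and C7'), the benzylic ring ethers C2–O1 and C5–O1 (hydrogenolysis, Lewis-acid ionisation) and the secondary benzylic alcohol. The real difficulty is twofold: the crowded, contra-thermodynamic cis,cis arrangement C2–C3–C4 beside a trans C4–C5 junction, and the need to tell the ring A phenol (free in the product) from the ring B phenol (alkylated). Every carbonyl intermediate with an α-CH(CH3) centre that is cis to its neighbour is at risk of epimerisation. The key step exploits that C3 and C4 with their cis methyl groups are a cis-2-butene unit flanked by two carbon–carbon bonds (C2–C3 and C4–C5): both bonds can be made together by [2+2] cycloaddition of a ring B aryl keteniminium ion, and O1 is afterwards inserted between C2 and C5.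

## Logic of the disconnections

21 from 20. The two phenolic O–Si bonds (ring A and ring C) are cut last. Both phenols wear the same fluoride-labile group, so the final operation is neither acidic nor reductive. The forward step must be buffered so that phenoxides do not start quinone methide chemistry at C7', C2 or C5.

20 from 19. The C7'–H bond is cut, turning the carbinol into a ketone. C7' is then derived from C8' by internal (chelate) control, so only one side-chain stereocentre has to be imported. The forward reduction must give the erythro isomer without epimerising the α-aryloxy ketone.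

19 from 17 and 18 (18 from 10). The C7'–ring C bond is cut to an N-methoxy-N-methylamide and an arylmagnesium bromide. Ring C then comes from the same aryl bromide as ring A, and the magnesium reagent is chosen because the amide carries an acidic α-aryloxy C–H. The forward addition must stop at the ketone stage and must not deprotonate C8'.

17 from 14 and 16, and 16 from 15. The O–C8' bond is cut with inversion, which traces C8' (R) to the (S)-lactate pool. The demand is a clean SN2 event at a secondary carbon and a single free phenol in 14.

14 from 13. The ring B O–H is traced back to an O–benzyl bond. Benzyl on ring B against silyl on ring A is what distinguishes the two phenols. The forward hydrogenolysis must spare the benzylic C2–O1 and C5–O1 bonds.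

13 from 12, and 12 from 8 and 11 (11 from 10). The C2–H bond and then the C2–ring A bond are cut, so C2 becomes a lactone carbonyl. This removes ring A and one stereocentre and leaves a three-stereocentre lactone. Forward, the aryllithium must add without enolising C3, and hydride must reach C2 from the face away from the methyl groups so that ring A ends cis to them.

8 from 7. O1 is taken out from between C2 and C5, leaving a four-membered ketone. The ring oxygen therefore need not be present during carbon–carbon bond formation. Forward, the aryl-bearing carbon must migrate, with retention, in the oxygen insertion.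

7 from 3 and 4 (through 5 and 6). The C2–C3 and C4–C5 bonds are cut together. This returns the cis-dimethyl unit to 4 and all remaining carbons of the ring to 3. The forward step must keep the alkene geometry, choose one of the two mirror-image orientations of 4 on 5, and leave the aryl-bearing carbon free to equilibrate to trans.

3 from 1 and 2; 10 from 9. An amide C–N bond and a phenol O–Si bond are cut, leading to catalogue compounds. The only demand is that the amide coupling does not touch the auxiliary stereocentre.

## Other disconnections considered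

Alternative 1: The cut removes a one-carbon benzylidene unit carrying ring B, i.e. the C4–C5 and C5–O1 bonds of the 2,3-dihydrofuran A1. This leaves the ring A enone A2, in which C2 is the carbonyl carbon and C3=C4 the alkene. In the forward step the carbene released from tosylhydrazone A3 under Rh2(OAc)4 catalysis is passed to a catalytic chiral sulfide; the sulfonium ylide adds to C4 of A2, the enolate oxygen closes on the benzylic carbon, and Sc(OTf)3 completes the ring closure to A1.
- In its favour: it is catalytic in the chiral controller and convergent, and A1 already carries ring A (silyl) and ring B (benzyl) with the same protecting pattern as 13. One hydrogenation could saturate C2=C3 and remove the benzyl group, arriving at 14 a step or two sooner than the chosen plan. On step economy it is the better route, and on convergence and protecting-group logic it is the equal.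
- Against it: the acceptor is an α,β-dimethyl enone, twisted and hindered at C4, whereas this ylide chemistry is at its best with unhindered aryl enones. The electron-rich benzylidene precursor is prone to self-coupling. The Lewis-acid stage passes through a ring-opened benzylic cation, so C5 rests on thermodynamic reclosure (acceptable, trans). C3 is sp2 in A1, so the crowded C2/C3 cis pair still has to be created by hydrogenating a tetrasubstituted enol ether from the face that carries ring B and is anti to the C4 methyl. That facial preference is not secured, and hydrogenolysis of benzylic C–O bonds competes.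
- Comparison: in the chosen plan C3 and C4 come stereospecifically from alkene geometry and only C2 is set late; here C4 is set by the catalyst and C2/C3 by a face-selective hydrogenation. The chosen plan is longer but structurally more secure.

Alternative 2: The cut is the C5–O1 bond of oxolane A4, leading to the open-chain phenol A5. In the forward step DDQ dehydrogenates the 4-hydroxybenzyl CH2 of A5 to the para-quinone methide A6, and the C2 hydroxyl adds to C5 in a 5-exo closure.
- In its favour: it is biomimetic and mild, and it passes through no carbonyl compound with an epimerisable α-centre. C5 is made last and should settle trans to the C4 methyl. A4 emerges with the ring B phenol free and ring A benzylated (the benzyl-bearing ring of A4 is ring A), so the two phenols are already differentiated for side-chain attachment. On these points it is the equal or the better of the chosen plan.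
- Against it: the ring closure builds only one bond and one stereocentre. The syn,anti triad C2–C3–C4 must be assembled beforehand in acyclic A5 by a separate multistep sequence that the key step does not shorten. DDQ can also oxidise or ionise the electron-rich benzylic carbinol at C2. The benzyl group would have to leave ring A at the very end, by hydrogenolysis in the presence of the benzylic alcohol and three benzylic C–O bonds, where the chosen plan ends with fluoride.
- Comparison: mechanistically the closure is simpler than a cycloaddition plus oxygen insertion, but overall step count is expected to be higher and the stereochemical burden is moved, not removed.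

Alternative 3: The cut is the C2–C3 bond and the acyl C–O bond of lactone A7. In the forward step a chiral triazolium-derived carbene converts tiglic aldehyde A8 into a homoenolate whose β-carbon adds to aldehyde A9; the alkoxide then closes the γ-lactone on the acyl azolium.
- In its favour: two catalogue compounds, one catalytic step, no auxiliary. A7 is all-cis, so its aryl group is ring A and its three stereocentres are C2, C3 and C4 of the target: the difficult triad would be made at once. In step economy and in directness toward that triad it is better than the chosen plan.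
- Against it: α-substituted enals are reluctant homoenolate precursors, and an electron-rich, unactivated aryl aldehyde is a weak acceptor, so benzoin-type and self-annulation pathways are expected to compete. The carbon α to the lactone carbonyl (C4 of the target) is set by a protonation with no element enforcing cis, and cis is the less stable, epimerisable arrangement. Ring B must then be attached at the lactone carbon (C5) trans to the C4 methyl, yet hydride reduction of the derived hemiketal would be expected to place ring B cis (all-cis oxolane), so the endgame would need an aryl nucleophile adding to a lactol-derived cation instead. The benzyl group again ends on ring A.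
- Comparison: the chosen plan derives the cis methyl pair from alkene geometry and sets C5 by equilibration and C2 by hydride delivery, each with a clear controlling element, at the cost of more steps.

Key step: step 2

Remarks on the chemistry (assumptions):
- Locants used throughout: O1, C2 (ring A), C3, C4, C5 (ring B); side chain C7' (carbinol, ring C) and C8' (ether carbon).
- The enantiomer of the auxiliary that directs the cycloaddition to 7 as drawn is the one used.
- Acid 1 (the O-benzyl ether of homovanillic acid) is taken as a catalogue compound, which saves the benzylation/saponification detour.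
- Descriptors used: oxolane (2S,3R,4S,5S), side chain (7'S,8'R) erythro, 7 (2S,3S,4R), 8 (3R,4S,5S). The side-chain partner must be (S)-configured because the O–C8' bond is formed with inversion.

Step 1
Reactants: 1 (4-benzyloxy-3-methoxyphenyl)acetic acid; 2 2-(methoxymethyl)pyrrolidine (enantiomer chosen for 7)
Product: 3 2-(4-benzyloxy-3-methoxyphenyl)-1-[2-(methoxymethyl)pyrrolidin-1-yl]ethan-1-one
Conditions: DIC, HOBt (cat.), CH2Cl2, 0 °C → rt
Reagents that add atoms: none
Why: Carbodiimide amide coupling through the HOBt active ester; an unhindered arylacetic acid and a secondary amine couple readily, and the auxiliary stereocentre is not involved.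

Step 2
Reactants: 3 2-(4-benzyloxy-3-methoxyphenyl)-1-[2-(methoxymethyl)pyrrolidin-1-yl]ethan-1-one; 4 cis-2-butene
Product: 7 (2S,3S,4R)-2-(4-benzyloxy-3-methoxyphenyl)-3,4-dimethylcyclobutan-1-one, via keteniminium triflate 5 (not isolated), via cyclobutaniminium triflate 6 (not isolated)
Conditions: Tf2O, 2,4,6-collidine, cis-2-butene (excess, condensed), CH2Cl2, sealed vessel, −20 °C → 40 °C; then H2O, NaHCO3, rt (Et3N, CH2Cl2 if needed to complete equilibration)
Reagents that add atoms: water, O
Why: Tf2O converts the amide into an O-triflyl iminium ion from which collidine removes the benzylic proton to give keteniminium ion 5; the closest known reaction type is the keteniminium–alkene [2+2] cycloaddition used to make cyclobutanones from tertiary amides, including amides of 2-substituted pyrrolidines. The π bond of 4 attacks the electrophilic central carbon of 5 in the plane of its aryl and hydrogen substituents from the hydrogen side, and the developing secondary carbenium centre is captured at once by the enamine carbon, so the four-membered ring closes by a second C–C bond formation within a concerted but non-synchronous (or very short-lived stepwise) suprafacial addition to the alkene. Because no rotation about the former C=C bond of 4 intervenes, the two methyl groups stay cis in 6. The nitrogen substituents of 5 lie above and below the plane of the ketene C=C bond, so the methoxymethyl-bearing carbon of the auxiliary disfavours one of the two mirror-image orientations of the incoming alkene and thereby fixes the absolute configuration of the two methyl-bearing carbons (C3 and C4 of 7). The aryl-bearing carbon forms without reliable control, but it is benzylic and α to the iminium and later the carbonyl group, so it equilibrates through the enamine or enol during the bicarbonate hydrolysis and settles trans to its neighbouring methyl group (2S). Water supplies the carbonyl oxygen and releases the auxiliary for recovery. Regioselectivity is not an issue because 4 is symmetrical; the selectivity needed is capture of 5 by the alkene rather than by the electron-rich ring of a second molecule, which a large excess of condensed 4, moderate dilution and slow addition of Tf2O should secure. The methyl-bearing α-carbon is far less acidic than the benzylic one, so the mild base leaves the cis-dimethyl relationship intact.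

Step 3
Reactants: 7 (2S,3S,4R)-2-(4-benzyloxy-3-methoxyphenyl)-3,4-dimethylcyclobutan-1-one
Product: 8 (3R,4S,5S)-5-(4-benzyloxy-3-methoxyphenyl)-3,4-dimethyloxolan-2-one
Conditions: mCPBA, NaHCO3, CH2Cl2, 0 °C → rt
Reagents that add atoms: mCPBA, O=C(OO)c1cccc(Cl)c1
Why: Baeyer–Villiger oxidation, fast for a strained cyclobutanone under buffered conditions; in the Criegee intermediate the secondary benzylic carbon with the electron-rich aryl group should migrate in preference to the secondary alkyl carbon. Migration proceeds with retention, so oxygen enters between the carbonyl carbon and the aryl carbon and no stereocentre changes (aryl trans to the adjacent methyl, methyls cis).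

Step 4
Reactants: 9 4-bromo-2-methoxyphenol
Product: 10 (4-bromo-2-methoxyphenoxy)triisopropylsilane
Conditions: TIPSCl, imidazole, DMF, rt
Reagents that add atoms: triisopropylsilyl chloride, CC(C)[Si](Cl)(C(C)C)C(C)C
Why: Silylation of a phenol; the bulky triisopropylsilyl ether is chosen because it tolerates aryllithium and arylmagnesium formation, BF3·OEt2 at −78 °C, hydrogenolysis, Mitsunobu and borohydride conditions and leaves cleanly with fluoride.

Step 5
Reactants: 8 (3R,4S,5S)-5-(4-benzyloxy-3-methoxyphenyl)-3,4-dimethyloxolan-2-one; 10 (4-bromo-2-methoxyphenoxy)triisopropylsilane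
Product: 12 (3R,4S,5S)-5-(4-benzyloxy-3-methoxyphenyl)-2-[3-methoxy-4-(triisopropylsilyloxy)phenyl]-3,4-dimethyloxolan-2-ol as anomer mixture, via aryllithium 11 (not isolated)
Conditions: 10, n-BuLi, THF, −78 °C; then 8, −78 °C; AcOH, −78 °C → rt
Reagents that add atoms: none
Why: Bromine–lithium exchange followed by 1,2-addition of the aryllithium to the lactone carbonyl; the lithium hemiketal alkoxide persists at −78 °C, which prevents a second addition. The cold acidic quench protects the α-centre C3; the anomeric centre is of no consequence because it is removed in the next step.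

Step 6
Reactants: 12 (3R,4S,5S)-5-(4-benzyloxy-3-methoxyphenyl)-2-[3-methoxy-4-(triisopropylsilyloxy)phenyl]-3,4-dimethyloxolan-2-ol
Product: 13 (2S,3R,4S,5S)-5-(4-benzyloxy-3-methoxyphenyl)-2-[3-methoxy-4-(triisopropylsilyloxy)phenyl]-3,4-dimethyloxolane
Conditions: Et3SiH, BF3·OEt2, CH2Cl2, −78 °C; Et3N then aq. NaHCO3 at −78 °C
Reagents that add atoms: none
Why: Ionic hydrogenation of a hemiketal: BF3 ionises C2–OH to the aryl-stabilised oxocarbenium ion and the silane delivers hydride to C2 from the face opposite the adjacent C3 methyl (and the C4 methyl), so ring A ends cis to both methyl groups (C2 S). Silane present from the start and a cold basic quench are meant to outrun Lewis-acid epimerisation of the benzylic ether carbons and enol ether formation at C3.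

Step 7
Reactants: 13 (2S,3R,4S,5S)-5-(4-benzyloxy-3-methoxyphenyl)-2-[3-methoxy-4-(triisopropylsilyloxy)phenyl]-3,4-dimethyloxolane
Product: 14 2-methoxy-4-{(2S,3S,4R,5S)-5-[3-methoxy-4-(triisopropylsilyloxy)phenyl]-3,4-dimethyloxolan-2-yl}phenol
Conditions: H2 (1 atm), 10% Pd/C, EtOAc, rt, stopped at full conversion
Reagents that add atoms: none
Why: Hydrogenolysis of an aryl benzyl ether, which is much faster than cleavage of the secondary benzylic ring C–O bonds in a neutral, non-protic solvent at ambient pressure; the aryl silyl ether is inert and no stereocentre is touched.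

Step 8
Reactants: 15 ethyl (S)-lactate
Product: 16 (2S)-2-hydroxy-N-methoxy-N-methylpropanamide
Conditions: MeNH(OMe)·HCl, i-PrMgCl, THF, −20 °C → 0 °C; aq. NH4Cl
Reagents that add atoms: N,O-dimethylhydroxylamine hydrochloride, CNOC.Cl
Why: Aminolysis of the ester by the magnesium amide of N,O-dimethylhydroxylamine; the hydroxyl is carried as its magnesium alkoxide, which disfavours enolisation, so the (S) configuration is retained.

Step 9
Reactants: 14 2-methoxy-4-{(2S,3S,4R,5S)-5-[3-methoxy-4-(triisopropylsilyloxy)phenyl]-3,4-dimethyloxolan-2-yl}phenol; 16 (2S)-2-hydroxy-N-methoxy-N-methylpropanamide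
Product: 17 (2R)-N-methoxy-2-(2-methoxy-4-{(2S,3S,4R,5S)-5-[3-methoxy-4-(triisopropylsilyloxy)phenyl]-3,4-dimethyloxolan-2-yl}phenoxy)-N-methylpropanamide
Conditions: PPh3, DIAD, THF, 0 °C → rt
Reagents that add atoms: none
Why: Mitsunobu etherification: the phenol is acidic enough to protonate the betaine, and its phenoxide displaces the alkoxyphosphonium group of the secondary α-hydroxy amide by SN2 with inversion, turning (S) into the required (R) at C8'. Compound 14 has only one free phenol, so the side chain can go only onto ring B.

Step 10
Reactants: 17 (2R)-N-methoxy-2-(2-methoxy-4-{(2S,3S,4R,5S)-5-[3-methoxy-4-(triisopropylsilyloxy)phenyl]-3,4-dimethyloxolan-2-yl}phenoxy)-N-methylpropanamide; 10 (4-bromo-2-methoxyphenoxy)triisopropylsilane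
Product: 19 (2R)-2-(2-methoxy-4-{(2S,3S,4R,5S)-5-[3-methoxy-4-(triisopropylsilyloxy)phenyl]-3,4-dimethyloxolan-2-yl}phenoxy)-1-[3-methoxy-4-(triisopropylsilyloxy)phenyl]propan-1-one, via arylmagnesium bromide 18 (not isolated)
Conditions: 10, Mg turnings (I2-activated), THF, rt → 40 °C; then 17, THF, −20 °C → 0 °C; AcOH, −20 °C → rt
Reagents that add atoms: none
Why: Weinreb ketone synthesis with the aryl Grignard reagent formed by magnesium insertion into the C–Br bond of 10: the magnesium-chelated tetrahedral adduct survives until the quench, so there is no over-addition and the ketone is never exposed to the organometallic. The Grignard reagent is less basic than an aryllithium, so addition should outrun deprotonation at C8', and the cold acidic quench keeps the α-aryloxy ketone from epimerising.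

Step 11
Reactants: 19 (2R)-2-(2-methoxy-4-{(2S,3S,4R,5S)-5-[3-methoxy-4-(triisopropylsilyloxy)phenyl]-3,4-dimethyloxolan-2-yl}phenoxy)-1-[3-methoxy-4-(triisopropylsilyloxy)phenyl]propan-1-one
Product: 20 (1S,2R)-2-(2-methoxy-4-{(2S,3S,4R,5S)-5-[3-methoxy-4-(triisopropylsilyloxy)phenyl]-3,4-dimethyloxolan-2-yl}phenoxy)-1-[3-methoxy-4-(triisopropylsilyloxy)phenyl]propan-1-ol
Conditions: Zn(BH4)2, Et2O, −20 °C → 0 °C; aq. NH4Cl
Reagents that add atoms: none
Why: Chelation-controlled (Cram chelate) reduction: zinc bridges the carbonyl oxygen and the α-aryloxy oxygen (assisted by the neighbouring methoxy group), and hydride enters from the side of the C8' hydrogen rather than the C8' methyl. This gives the erythro alcohol, C7' (S) from C8' (R); the neutral, non-basic reagent does not epimerise C8'.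

Step 12
Reactants: 20 (1S,2R)-2-(2-methoxy-4-{(2S,3S,4R,5S)-5-[3-methoxy-4-(triisopropylsilyloxy)phenyl]-3,4-dimethyloxolan-2-yl}phenoxy)-1-[3-methoxy-4-(triisopropylsilyloxy)phenyl]propan-1-ol
Product: 21 (1S,2R)-1-(4-hydroxy-3-methoxyphenyl)-2-{4-[(2S,3S,4R,5S)-5-(4-hydroxy-3-methoxyphenyl)-3,4-dimethyloxolan-2-yl]-2-methoxyphenoxy}propan-1-ol
Conditions: Bu4NF, AcOH, THF, 0 °C
Reagents that add atoms: none
Why: Fluoride cleavage of the two aryl silyl ethers; the acetic acid buffer keeps the liberated phenols protonated, so no quinone methide forms at C7', C2 or C5 and all six stereocentres are untouched.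

Compound list
1 | (4-benzyloxy-3-methoxyphenyl)acetic acid | COc1cc(CC(=O)O)ccc1OCc1ccccc1 | starting material
2 | 2-(methoxymethyl)pyrrolidine (one enantiomer, drawn without its configuration here and in 3, 5 and 6) | COCC1CCCN1 | starting material
3 | 2-(4-benzyloxy-3-methoxyphenyl)-1-[2-(methoxymethyl)pyrrolidin-1-yl]ethan-1-one | COc1cc(CC(=O)N2CCCC2COC)ccc1OCc1ccccc1 | intermediate
4 | cis-2-butene | C/C=C\C | starting material
5 | 1-[2-(4-benzyloxy-3-methoxyphenyl)ethenylidene]-2-(methoxymethyl)pyrrolidin-1-ium triflate (keteniminium salt) | COc1cc(C=C=[N+]2CCCC2COC)ccc1OCc1ccccc1.[O-]S(=O)(=O)C(F)(F)F | intermediate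
6 | 1-[(3S,4R)-2-(4-benzyloxy-3-methoxyphenyl)-3,4-dimethylcyclobutylidene]-2-(methoxymethyl)pyrrolidin-1-ium triflate (methyls cis; aryl-bearing carbon not yet settled) | COCC1CCC[N+]1=C2C(c3ccc(OCc4ccccc4)c(OC)c3)[C@@H](C)[C@H]2C.[O-]S(=O)(=O)C(F)(F)F | intermediate
7 | (2S,3S,4R)-2-(4-benzyloxy-3-methoxyphenyl)-3,4-dimethylcyclobutan-1-one | O=C1[C@H](c2ccc(OCc3ccccc3)c(OC)c2)[C@@H](C)[C@H]1C | intermediate
8 | (3R,4S,5S)-5-(4-benzyloxy-3-methoxyphenyl)-3,4-dimethyloxolan-2-one | O=C1O[C@H](c2ccc(OCc3ccccc3)c(OC)c2)[C@@H](C)[C@H]1C | intermediate
9 | 4-bromo-2-methoxyphenol | COc1cc(Br)ccc1O | starting material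
10 | (4-bromo-2-methoxyphenoxy)triisopropylsilane | COc1cc(Br)ccc1O[Si](C(C)C)(C(C)C)C(C)C | intermediate
11 | [3-methoxy-4-(triisopropylsilyloxy)phenyl]lithium | [Li]c1ccc(O[Si](C(C)C)(C(C)C)C(C)C)c(OC)c1 | intermediate
12 | (3R,4S,5S)-5-(4-benzyloxy-3-methoxyphenyl)-2-[3-methoxy-4-(triisopropylsilyloxy)phenyl]-3,4-dimethyloxolan-2-ol (anomer mixture, in equilibrium with the open hydroxy ketone) | COc1cc(C2(O)O[C@H](c3ccc(OCc4ccccc4)c(OC)c3)[C@@H](C)[C@H]2C)ccc1O[Si](C(C)C)(C(C)C)C(C)C | intermediate
13 | (2S,3R,4S,5S)-5-(4-benzyloxy-3-methoxyphenyl)-2-[3-methoxy-4-(triisopropylsilyloxy)phenyl]-3,4-dimethyloxolane | COc1cc([C@H]2O[C@H](c3ccc(OCc4ccccc4)c(OC)c3)[C@@H](C)[C@H]2C)ccc1O[Si](C(C)C)(C(C)C)C(C)C | intermediate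
14 | 2-methoxy-4-{(2S,3S,4R,5S)-5-[3-methoxy-4-(triisopropylsilyloxy)phenyl]-3,4-dimethyloxolan-2-yl}phenol | COc1cc([C@H]2O[C@H](c3ccc(O)c(OC)c3)[C@@H](C)[C@H]2C)ccc1O[Si](C(C)C)(C(C)C)C(C)C | intermediate
15 | ethyl (S)-lactate | CCOC(=O)[C@H](C)O | starting material
16 | (2S)-2-hydroxy-N-methoxy-N-methylpropanamide | C[C@H](O)C(=O)N(C)OC | intermediate
17 | (2R)-N-methoxy-2-(2-methoxy-4-{(2S,3S,4R,5S)-5-[3-methoxy-4-(triisopropylsilyloxy)phenyl]-3,4-dimethyloxolan-2-yl}phenoxy)-N-methylpropanamide | COc1cc([C@H]2O[C@H](c3ccc(O[C@H](C)C(=O)N(C)OC)c(OC)c3)[C@@H](C)[C@H]2C)ccc1O[Si](C(C)C)(C(C)C)C(C)C | intermediate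
18 | bromo[3-methoxy-4-(triisopropylsilyloxy)phenyl]magnesium (aryl Grignard reagent) | COc1cc([Mg]Br)ccc1O[Si](C(C)C)(C(C)C)C(C)C | intermediate
19 | (2R)-2-(2-methoxy-4-{(2S,3S,4R,5S)-5-[3-methoxy-4-(triisopropylsilyloxy)phenyl]-3,4-dimethyloxolan-2-yl}phenoxy)-1-[3-methoxy-4-(triisopropylsilyloxy)phenyl]propan-1-one | COc1cc([C@H]2O[C@H](c3ccc(O[C@H](C)C(=O)c4ccc(O[Si](C(C)C)(C(C)C)C(C)C)c(OC)c4)c(OC)c3)[C@@H](C)[C@H]2C)ccc1O[Si](C(C)C)(C(C)C)C(C)C | intermediate
20 | (1S,2R)-2-(2-methoxy-4-{(2S,3S,4R,5S)-5-[3-methoxy-4-(triisopropylsilyloxy)phenyl]-3,4-dimethyloxolan-2-yl}phenoxy)-1-[3-methoxy-4-(triisopropylsilyloxy)phenyl]propan-1-ol | COc1cc([C@H]2O[C@H](c3ccc(O[C@H](C)[C@@H](O)c4ccc(O[Si](C(C)C)(C(C)C)C(C)C)c(OC)c4)c(OC)c3)[C@@H](C)[C@H]2C)ccc1O[Si](C(C)C)(C(C)C)C(C)C | intermediate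
21 | (1S,2R)-1-(4-hydroxy-3-methoxyphenyl)-2-{4-[(2S,3S,4R,5S)-5-(4-hydroxy-3-methoxyphenyl)-3,4-dimethyloxolan-2-yl]-2-methoxyphenoxy}propan-1-ol | COc1cc([C@H]2O[C@H](c3ccc(O[C@H](C)[C@@H](O)c4ccc(O)c(OC)c4)c(OC)c3)[C@@H](C)[C@H]2C)ccc1O | target

Total step count: 12. Longest linear sequence: 10 steps (steps 1, 2, 3, 5, 6, 7, 9, 10, 11, 12); steps 4 and 8 prepare the two side branches.

Least certain steps

Step 2 (key step). Three things may go wrong: weak facial discrimination by the auxiliary; self-consumption of the aldo-keteniminium ion (attack by the electron-rich ring of a second molecule, oligomerisation) before the gaseous alkene captures it; and over-equilibration that also epimerises the methyl-bearing α-carbon. If selectivity or capture is poor, the fallback bypasses 7 and sets out from 9. Benzylation (BnBr, K2CO3, DMF) gives 1-(benzyloxy)-4-bromo-2-methoxybenzene F1. Bromine–lithium exchange (n-BuLi, THF, −78 °C) gives [4-(benzyloxy)-3-methoxyphenyl]lithium F2, which Zn(OTf)2 converts into [4-(benzyloxy)-3-methoxyphenyl]zinc triflate F3. Enantioselective ring-opening arylation of meso-2,3-dimethylsuccinic anhydride F4 (from commercial meso-2,3-dimethylsuccinic acid and acetyl chloride), catalysed by [Rh(cod)Cl]2 with a TADDOL-derived phosphoramidite ligand of the appropriate hand, should give (2R,3S)-4-(4-benzyloxy-3-methoxyphenyl)-2,3-dimethyl-4-oxobutanoic acid F5. The cis methyl pair then comes from the meso anhydride and the absolute configuration from the catalyst. Felkin–Anh reduction of the aryl ketone with LiBH(s-Bu)3 (THF, −78 °C) should give (2R,3S,4S)-4-(4-benzyloxy-3-methoxyphenyl)-4-hydroxy-2,3-dimethylbutanoic acid F6, which lactonises on acidic work-up. The fallback comes back to the route at 8.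

Step 6. Hydride delivery may lack facial selectivity, because ring B at C5 sits on the face that must be attacked while the two methyl groups shield the other. BF3 may also reopen the product at C2 or C5 to an aryl-stabilised cation that recloses to the more stable 2,3-trans isomer, and oxocarbenium–enol ether tautomerism may erode C3. The fallback sets out from 12. Acid-catalysed dehydration (camphorsulfonic acid, toluene) gives (2S,3S)-2-(4-benzyloxy-3-methoxyphenyl)-5-[3-methoxy-4-(triisopropylsilyloxy)phenyl]-3,4-dimethyl-2,3-dihydrofuran F12 (the same substance as A1). Hydrogenation (H2, Pd/C, EtOAc) should add hydrogen syn across C2=C3 from the face away from the allylic C4 methyl, setting C2 and C3 together and cleaving the benzyl ether in the same operation. This fallback has its own facial-selectivity uncertainty, with different controlling groups. It comes back at 14.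

Step 5. The basic aryllithium may enolise the lactone at C3 (returning material as a C3 epimer mixture), or the lithium hemiketal may open to the ketone and add a second aryl group. The fallback sets out from 8. Aminolysis with AlMe3 and MeNH(OMe)·HCl gives (2R,3S,4S)-4-(4-benzyloxy-3-methoxyphenyl)-4-hydroxy-N-methoxy-N,2,3-trimethylbutanamide F9. Immediate silylation (Et3SiCl, imidazole) gives (2R,3S,4S)-4-(4-benzyloxy-3-methoxyphenyl)-N-methoxy-N,2,3-trimethyl-4-(triethylsilyloxy)butanamide F10. Addition of the aryllithium 11, generated from 10 as in step 5, then stops at the chelated adduct and should deliver (2R,3S,4S)-4-(4-benzyloxy-3-methoxyphenyl)-1-[3-methoxy-4-(triisopropylsilyloxy)phenyl]-2,3-dimethyl-4-(triethylsilyloxy)butan-1-one F11. Mild acid (AcOH, THF, H2O) removes the triethylsilyl group and the hydroxy ketone closes. The fallback comes back at 12.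

Step 3. Two secondary carbons compete for migration; insertion on the methyl-bearing side would give the regioisomeric lactone, and the peracid may attack the electron-rich ring. The fallback sets out from 7. Soft enolisation (TBSOTf, Et3N, CH2Cl2) toward the benzylic side gives tert-butyl{[(3S,4R)-2-(4-benzyloxy-3-methoxyphenyl)-3,4-dimethylcyclobut-1-en-1-yl]oxy}dimethylsilane F7. Ozonolysis (O3, CH2Cl2, −78 °C; Me2S) cleaves the enol ether double bond to tert-butyldimethylsilyl (2R,3S)-4-(4-benzyloxy-3-methoxyphenyl)-2,3-dimethyl-4-oxobutanoate F8, and mild aqueous hydrolysis of this silyl ester gives (2R,3S)-4-(4-benzyloxy-3-methoxyphenyl)-2,3-dimethyl-4-oxobutanoic acid F5, in which the new oxygen is necessarily on the aryl-bearing carbon. Reduction with LiBH(s-Bu)3 gives (2R,3S,4S)-4-(4-benzyloxy-3-methoxyphenyl)-4-hydroxy-2,3-dimethylbutanoic acid F6, which lactonises. The fallback comes back at 8.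

Step 9. The redox condensation may be sluggish with an ortho-methoxy phenol and a secondary alcohol flanked by a bulky amide, so that elimination to the acrylamide or alkylation of the hydrazide competes. The fallback sets out from 16. Sulfonylation (TsCl, Et3N, DMAP, CH2Cl2) gives (2S)-1-[methoxy(methyl)amino]-1-oxopropan-2-yl 4-methylbenzenesulfonate F13. Williamson etherification with the potassium phenoxide of 14 (K2CO3, MeCN, 40 °C) proceeds by SN2 with inversion. The fallback comes back at 17.

Further compounds
F1 | step 2 | 1-(benzyloxy)-4-bromo-2-methoxybenzene | COc1cc(Br)ccc1OCc1ccccc1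
F2 | step 2 | [4-(benzyloxy)-3-methoxyphenyl]lithium | [Li]c1ccc(OCc2ccccc2)c(OC)c1
F3 | step 2 | [4-(benzyloxy)-3-methoxyphenyl]zinc triflate | COc1cc([Zn]OS(=O)(=O)C(F)(F)F)ccc1OCc1ccccc1
F4 | step 2 | meso-2,3-dimethylsuccinic anhydride, (3R,4S)-3,4-dimethyloxolane-2,5-dione | C[C@@H]1C(=O)OC(=O)[C@@H]1C
F5 | step 2 | (2R,3S)-4-(4-benzyloxy-3-methoxyphenyl)-2,3-dimethyl-4-oxobutanoic acid | O=C(c1ccc(OCc2ccccc2)c(OC)c1)[C@@H](C)[C@@H](C)C(=O)O
F6 | step 2 | (2R,3S,4S)-4-(4-benzyloxy-3-methoxyphenyl)-4-hydroxy-2,3-dimethylbutanoic acid | O[C@H](c1ccc(OCc2ccccc2)c(OC)c1)[C@@H](C)[C@@H](C)C(=O)O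
F7 | step 3 | tert-butyl{[(3S,4R)-2-(4-benzyloxy-3-methoxyphenyl)-3,4-dimethylcyclobut-1-en-1-yl]oxy}dimethylsilane | CC(C)(C)[Si](C)(C)OC1=C(c2ccc(OCc3ccccc3)c(OC)c2)[C@@H](C)[C@H]1C
F8 | step 3 | tert-butyldimethylsilyl (2R,3S)-4-(4-benzyloxy-3-methoxyphenyl)-2,3-dimethyl-4-oxobutanoate | CC(C)(C)[Si](C)(C)OC(=O)[C@H](C)[C@H](C)C(=O)c1ccc(OCc2ccccc2)c(OC)c1
F9 | step 5 | (2R,3S,4S)-4-(4-benzyloxy-3-methoxyphenyl)-4-hydroxy-N-methoxy-N,2,3-trimethylbutanamide | O[C@H](c1ccc(OCc2ccccc2)c(OC)c1)[C@@H](C)[C@@H](C)C(=O)N(C)OC
F10 | step 5 | (2R,3S,4S)-4-(4-benzyloxy-3-methoxyphenyl)-N-methoxy-N,2,3-trimethyl-4-(triethylsilyloxy)butanamide | CC[Si](CC)(CC)O[C@H](c1ccc(OCc2ccccc2)c(OC)c1)[C@@H](C)[C@@H](C)C(=O)N(C)OC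
F11 | step 5 | (2R,3S,4S)-4-(4-benzyloxy-3-methoxyphenyl)-1-[3-methoxy-4-(triisopropylsilyloxy)phenyl]-2,3-dimethyl-4-(triethylsilyloxy)butan-1-one | CC[Si](CC)(CC)O[C@H](c1ccc(OCc2ccccc2)c(OC)c1)[C@@H](C)[C@@H](C)C(=O)c1ccc(O[Si](C(C)C)(C(C)C)C(C)C)c(OC)c1
F12 | step 6 | (2S,3S)-2-(4-benzyloxy-3-methoxyphenyl)-5-[3-methoxy-4-(triisopropylsilyloxy)phenyl]-3,4-dimethyl-2,3-dihydrofuran | COc1cc(C2=C(C)[C@H](C)[C@@H](c3ccc(OCc4ccccc4)c(OC)c3)O2)ccc1O[Si](C(C)C)(C(C)C)C(C)C
F13 | step 9 | (2S)-1-[methoxy(methyl)amino]-1-oxopropan-2-yl 4-methylbenzenesulfonate | C[C@H](OS(=O)(=O)c1ccc(C)cc1)C(=O)N(C)OC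
A1 | alternative 1 | (2S,3S)-2-(4-benzyloxy-3-methoxyphenyl)-5-[3-methoxy-4-(triisopropylsilyloxy)phenyl]-3,4-dimethyl-2,3-dihydrofuran | COc1cc(C2=C(C)[C@H](C)[C@@H](c3ccc(OCc4ccccc4)c(OC)c3)O2)ccc1O[Si](C(C)C)(C(C)C)C(C)C
A2 | alternative 1 | (E)-1-[3-methoxy-4-(triisopropylsilyloxy)phenyl]-2-methylbut-2-en-1-one | C/C=C(\C)C(=O)c1ccc(O[Si](C(C)C)(C(C)C)C(C)C)c(OC)c1
A3 | alternative 1 | N'-[(E)-(4-benzyloxy-3-methoxyphenyl)methylidene]-4-methylbenzenesulfonohydrazide | COc1cc(/C=N/NS(=O)(=O)c2ccc(C)cc2)ccc1OCc1ccccc1
A4 | alternative 2 | (2S,3R,4S,5S)-2-(4-benzyloxy-3-methoxyphenyl)-5-(4-hydroxy-3-methoxyphenyl)-3,4-dimethyloxolane | COc1cc([C@H]2O[C@H](c3ccc(O)c(OC)c3)[C@@H](C)[C@H]2C)ccc1OCc1ccccc1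
A5 | alternative 2 | (1S,2R,3R)-1-(4-benzyloxy-3-methoxyphenyl)-4-(4-hydroxy-3-methoxyphenyl)-2,3-dimethylbutan-1-ol | COc1cc([C@@H](O)[C@H](C)[C@H](C)Cc2ccc(O)c(OC)c2)ccc1OCc1ccccc1
A6 | alternative 2 | para-quinone methide of A5, 4-[4-(4-benzyloxy-3-methoxyphenyl)-4-hydroxy-2,3-dimethylbutylidene]-2-methoxycyclohexa-2,5-dien-1-one with the chain configuration of A5 | O=C1C=CC(=C[C@@H](C)[C@@H](C)[C@H](O)c2ccc(OCc3ccccc3)c(OC)c2)C=C1OC
A7 | alternative 3 | (3S,4R,5S)-5-(4-benzyloxy-3-methoxyphenyl)-3,4-dimethyloxolan-2-one | COc1cc([C@H]2OC(=O)[C@@H](C)[C@H]2C)ccc1OCc1ccccc1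
A8 | alternative 3 | tiglic aldehyde, (E)-2-methylbut-2-enal | C/C=C(\C)C=O
A9 | alternative 3 | 4-benzyloxy-3-methoxybenzaldehyde | COc1cc(C=O)ccc1OCc1ccccc1
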